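0.972 mM h⁻¹ is the fastest the solid reagent can feed partner into this flask, and I hand over the flask with that figure in mind.

left-handed substrate 20 mM; solid reagent 60.0 mM; catalyst 62 µM; added ligand 0.26 mM; right-handed substrate 20 mM

    partner + catalyst + right-handed substrate → catalyst + right-handed product (k1 = 97.8 M⁻² s⁻¹)
    solid reagent ⇌ partner, rate k2*(cs2 - [partner]) while solid is left; crystals form when [partner] > cs2 (cs2 = 2.5 mM, k2 = 1.08 × 10⁻⁴ s⁻¹)
    catalyst + added ligand ⇌ idle complex (K3 = 1240 M⁻¹, k3 = 26.7 M⁻¹ s⁻¹)
    partner + catalyst + left-handed substrate → catalyst + left-handed product (k4 = 270 M⁻² s⁻¹)

- the form that holds most of the catalyst when 20 % of the left-handed substrate and right-handed substrate together are converted (catalyst / idle complex)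
- its share of the catalyst then
- factor on the rate of making left-handed product when 20 % of the left-handed substrate and right-handed substrate together are converted if catalyst is charged twice over
- factor on the rate when 20 % of the left-handed substrate and right-handed substrate together are converted if catalyst is charged at 600 µM instead

I start with the catalyst. Added ligand binds it at 25 h⁻¹ per catalyst, far faster than the dissolution coefficient of 0.39 h⁻¹, so I take that binding as balanced and go round twice, the second time with the ligand held in idle complex taken off:

free share, first round = 1 / (1 + K × ligand) = 75.6 %

free share, second round = 76.7 %

The form that holds most is then catalyst, at 76.7 %.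

When you come, 8.00 mM of substrate has reacted. Splitting that by the two constants leaves about 14.1 mM left-handed and 17.9 mM right-handed substrate. Now I divide the first-order rate at which free catalyst uses partner by the dissolution coefficient:

drain ratio = (k1 × right-handed + k4 × left-handed) × free catalyst / k2 = 2.45

This drain ratio is what I carry. Setting dissolving equal to use gives:

partner = solubility / (1 + drain ratio) = 0.725 mM

The rate goes with free catalyst times partner. With the free share held, n times the catalyst gives a factor n(1 + D)/(1 + nD). Don't add catalyst to hurry the flask: twice the charge gives 1.17, and 600 µM gives 1.35.

The forecast says catalyst at 76.7 %, with factors 1.17 and 1.36, the last not quite mine: “extra catalyst mostly depletes partner and the rate saturates at the dissolution limit”.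

The flask reaches 20 % conversion at 11.9 h with catalyst at 76.7 % and factors 1.17 and 1.37.

At 2.00 h this flask holds 0.577 mM partner, made 1.06 times as fast as it is used, each step taken net, so the balance assumed by the drain ratio, which I reckoned as 2.45 for the later moment of 20 % conversion, is already close. In the flask charged at 600 µM, with 83.4 % of the catalyst free at the same conversion and the substrates taken as I reckoned them, the drain ratio comes to 25.8, and the same balance gives an estimate of 0.0934 mM partner.

The numbers of this flask belong to no real substance; the result is computed.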